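**The fixed sum.** Nothing leaves this closed flask, so its species add up at each moment to the charge of 15 mM of starting material. You follow where that sum goes.

starting material 15 mM; time 10 h

    starting material → side product (k1 = 0.0402 /min)
    starting material → intermediate A (k2 = 0.00939 /min)
    intermediate A → intermediate B (k3 = 0.00382 /min)
    intermediate A ⇌ intermediate C (K4 = 0.254, k4 = 0.00534 /min)
    intermediate A ⇌ intermediate D (K5 = 40, k5 = 6.18 × 10⁻⁴ /min)
    intermediate B → target (k6 = 0.0104 /min)
    starting material → intermediate C (k7 = 0.0146 /min)
    crystals ⇌ target, rate k8*(cs8 - [target]) while solid is left; crystals form when [target] > cs8 (cs8 = 10 mM, k8 = 0.0762 /min)

- alpha: doubling the dissolution coefficient of step 8, all else as stated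
- gamma: doubling the solubility in step 8, all else as stated

- amount of target and crystals together at 10 h, in percent of the starting material charged
- the change that raises the amount of target and crystals together at 10 h, in percent of the starting material charged most ("none" if none brings more than 2 percentage points) (alpha / gamma / none)
- amount of target and crystals together at 10 h, in percent of the starting material charged, after alpha

- for target the crystals are counted in
- as a solid, counted per litre of solution: crystals
- run time (flask): 10 h

**The kept share.** Starting material goes to side product with 0.0402 /min, and to intermediates A and C with 0.00939 /min and 0.0146 /min. These steps are first order, so their rates stand in the ratio of their constants at each moment, and side product has no way back. The part of the charge that escapes side product, the kept share (the selectivity of this branch), is therefore the sum of the second and third constants over the sum of the three: 37.4%.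

**My reckoning.** The kept share of the charge is 5.61 mM, the ceiling for target. Because this is below the solubility of 10 mM, I expect target to stay dissolved and no solid to form, so neither alpha nor gamma should gain anything. The ceiling is not y itself. Intermediate A has a half-life of 3.0 h by its step towards intermediate B alone, which is not short beside the 10 h run. I therefore commit to a y below 37.4%, without a closer figure, and to alpha leaving it unchanged.

**The forecast.** It gives y as 25.2% (range 24.7% to 25.7%), the best change as none, and 25.2% after alpha. Its grounds: “No crystals ever form, and none were charged, so step 8 is inactive and neither alpha nor gamma changes anything.”

**The simulation.** The flask gives y as 25.2%, the best change as none, and 25.2% after alpha, with a gain of 0 percentage points from alpha and 0 points from gamma. At 10.0 h this flask is a solution holding 3.78 mM of target and 0% crystals, while 12 points of the kept share has not arrived as target.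

**Left longer.** The neighbouring flask, left until 25 h, has the same charge and constants. Its kept share is again 37.4% and its ceiling 5.61 mM, still under the solubility. It reads 31.9%, or 4.79 mM, with 0% crystals. In that neighbouring flask, target at 31.9% and intermediate D at 5.09% together make 37.0%, just under the kept share of 37.4%.

All constants belong to no real substance; what happens was integrated by code.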